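Ring A is the 3-butanoyl-2,4,6-trihydroxyphenyl unit; ring B is 2-acetylfilicinic acid, numbered C1 (carbonyl), C2 (acetyl-bearing), C3 and C5 (enolised carbonyls), C4 (CMe2), C6 (bridge-bearing); a CH2 joins C6 to ring A.
Enabling feature: in ring B the C1 carbonyl lies between the acetyl-bearing C2 and C6, so the C6–C1 bond is a Claisen retron and ring B unfolds to the acyclic tetracarbonyl ester 8; the quaternary C4 leaves the terminal methyl (future C6) as the only enolisable ketone position of 8.
Ring closure turns C6 into the CH of a cyclic 1,3-diketone, and the bridge CH2 then lies between two enol-type carbons (C6 of ring B, C3 of ring A): a Mannich/Michael retron cut to [Me2N=CH2]I and butyrylphloroglucinol 3.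
Forward, in one pot: 8 → Claisen closure of C6–C1 → aminomethylation at C6 → loss of amine and Michael addition of 3 (three components, three C–C bonds, ring B).
8 comes from methyl acetoacetate and 2,2-dimethyl-3-oxobutanoyl chloride; 3 from phloroglucinol (ring A is bought aromatic); ring B is the only ring formed and is formed last.

Key step: step 4

Remark on the chemistry: the β-triketone ring and its open-chain precursors are written as one enol or keto tautomer each (the target in the tautomer of its given structure); the tautomers interconvert, and the target has no stereocentre, so no stereocontrol is needed.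

Step 1
Reactants: 1 phloroglucinol (benzene-1,3,5-triol), 2 butanoyl chloride
Product: 3 1-(2,4,6-trihydroxyphenyl)butan-1-one (butyrylphloroglucinol)
Conditions: AlCl3 (4 equiv), PhNO2, rt to 65 °C; ice/2 M HCl work-up
Reagents that add atoms: none
Why: Friedel–Crafts acylation of the strongly activated triol should stop at the mono-ketone because the chelated acyl group deactivates the ring toward a second acylation, and AlCl3 converts any aryl ester into the C-acyl product by Fries rearrangement.

Step 2
Reactants: 4 ethyl 2,2-dimethyl-3-oxobutanoate
Product: 5 2,2-dimethyl-3-oxobutanoic acid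
Conditions: KOH (1.2 equiv), H2O, 0 °C to 20 °C; then 2 M HCl, 0 °C, Et2O extraction, concentration below 20 °C, used at once
Reagents that add atoms: potassium hydroxide (supplies the carboxyl oxygen), [K+].[OH-]
Why: Saponification with cold dilute hydroxide, where acyl substitution at the ester should outrun retro-Claisen attack at the ketone, gives the α,α-disubstituted β-keto acid, which is kept cold because it decarboxylates on warming.

Step 3
Reactants: 5 2,2-dimethyl-3-oxobutanoic acid, 6 methyl 3-oxobutanoate (methyl acetoacetate)
Product: 8 methyl 2-acetyl-4,4-dimethyl-3,5-dioxohexanoate, via acid chloride 7 (not isolated)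
Conditions: (COCl)2 (1.1 equiv), DMF (cat.), CH2Cl2, 0 °C; then 6, MgCl2 (1 equiv), pyridine (2 equiv), CH2Cl2, 0 °C to rt; cold 1 M HCl work-up
Reagents that add atoms: oxalyl chloride, O=C(Cl)C(Cl)=O (its chlorine stays only in intermediate 7 and is lost again on the way to 8)
Why: Chloride 7 has a quaternary α-carbon and so cannot form a ketene, and MgCl2/pyridine soft enolisation of 6 directs the acylation to carbon (C-acylation of a magnesium β-keto ester enolate), the magnesium chelate of the 2-acyl-3-oxo ester product being too weak a nucleophile to react again.

Step 4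
Reactants: 8 methyl 2-acetyl-4,4-dimethyl-3,5-dioxohexanoate, 3 1-(2,4,6-trihydroxyphenyl)butan-1-one
Product: 12 the target 2-acetyl-6-[(3-butanoyl-2,4,6-trihydroxyphenyl)methyl]-3,5-dihydroxy-4,4-dimethylcyclohexa-2,5-dien-1-one, via acetylfilicinic acid 9 (not isolated), via aminomethyl trione 10 (not isolated), via methylidene trione 11 (not isolated)
Conditions: 8, LiN(SiMe3)2 (2.3 equiv), THF, –78 °C to 40 °C; then [Me2N=CH2]I (1.0 equiv), 0 °C to rt; then 3 (1.5 equiv), MeOH, 45 °C; cold 1 M HCl work-up
Reagents that add atoms: N,N-dimethylmethylideneammonium iodide (supplies the bridging CH2), C=[N+](C)C.[I-]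
Why: LiN(SiMe3)2 first forms the lithium chelate of the 2-acyl-3-oxo ester unit of 8 (hexanoate numbering, which becomes the ring B numbering) and then the ketone enolate at the terminal methyl C6, the only position left to enolise because C4 is quaternary and the acetyl methyl belongs to the already anionic chelate. The enolate carbon C6 attacks the ester carbonyl C1 and methoxide leaves (Claisen condensation in its Dieckmann form, the reaction type by which triketo esters are cyclised to acylphloroglucinols and 2-acylcyclohexane-1,3,5-triones), which closes ring B in the 6-(enolendo)-exo-trig mode. The step needs attack at the ester instead of aldol attack at the acetyl carbonyl: the chelate places the charge on the two ketone oxygens and holds the ester carbon on the side of the CMe2 arm, O-acylation to the enol lactone is reversed by the methoxide set free, and only C-acylation ends in the doubly deprotonated β-triketone 9, which is the thermodynamic sink. Ring closure turns the unactivated methyl carbon into the only hydrogen-bearing carbon of a cyclic 1,3-diketone enolate, so [Me2N=CH2]I aminomethylates exactly this carbon (Mannich reaction of a preformed enolate with an iminium salt) to give 10. When the acidic phenol 3 is added and the mixture is warmed, 10 loses Me2NH through its ammonium enolate form to give the methylidene trione 11, and ring carbon C3 of 3 adds to it (Michael addition of an acylphloroglucinol to an alkylidene β-triketone, the second half of the Knoevenagel–Michael union known for bridged acylphloroglucinol dimers); the two free ring positions of 3 are equivalent, and symmetric dimers are held back because all of 9 is aminomethylated before 3 is added in excess. No stereocentre is formed.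

Compound list
1 | phloroglucinol (benzene-1,3,5-triol) | Oc1cc(O)cc(O)c1 | starting material
2 | butanoyl chloride | CCCC(Cl)=O | starting material
3 | 1-(2,4,6-trihydroxyphenyl)butan-1-one (butyrylphloroglucinol) | CCCC(=O)c1c(O)cc(O)cc1O | intermediate
4 | ethyl 2,2-dimethyl-3-oxobutanoate | CCOC(=O)C(C)(C)C(C)=O | starting material
5 | 2,2-dimethyl-3-oxobutanoic acid | CC(=O)C(C)(C)C(O)=O | intermediate
6 | methyl 3-oxobutanoate (methyl acetoacetate) | COC(=O)CC(C)=O | starting material
7 | 2,2-dimethyl-3-oxobutanoyl chloride | CC(=O)C(C)(C)C(Cl)=O | intermediate
8 | methyl 2-acetyl-4,4-dimethyl-3,5-dioxohexanoate | COC(=O)C(C(C)=O)C(=O)C(C)(C)C(C)=O | intermediate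
9 | 2-acetyl-3,5-dihydroxy-4,4-dimethylcyclohexa-2,5-dien-1-one (2-acetylfilicinic acid) | CC(=O)C1=C(O)C(C)(C)C(O)=CC1=O | intermediate
10 | 2-acetyl-6-[(dimethylamino)methyl]-3,5-dihydroxy-4,4-dimethylcyclohexa-2,5-dien-1-one | CN(C)CC1=C(O)C(C)(C)C(O)=C(C(C)=O)C1=O | intermediate
11 | 2-acetyl-3-hydroxy-4,4-dimethyl-6-methylidenecyclohex-2-ene-1,5-dione | C=C1C(=O)C(C)(C)C(O)=C(C(C)=O)C1=O | intermediate
12 | 2-acetyl-6-[(3-butanoyl-2,4,6-trihydroxyphenyl)methyl]-3,5-dihydroxy-4,4-dimethylcyclohexa-2,5-dien-1-one (CNP0284663.0) | CCCC(=O)c1c(O)cc(O)c(CC2=C(O)C(C)(C)C(O)=C(C(C)=O)C2=O)c1O | target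

Total step count: 4. Longest linear sequence: 3 steps (4 → 5 → 8 → 12); step 1 supplies 3 for the convergent step 4.

Steps most likely to fail

Step 4. What may go wrong: loss of the acetyl group from the 2-acyl-3-oxo ester by retro-Claisen cleavage, or aldol closure of the C6 enolate onto the acetyl carbonyl instead of Claisen closure onto the ester; in the union stage, exchange of the bridge by retro-Michael reaction, which leads to symmetric dimers. The fallback keeps the same C6–C1 ring closure but adds the acetyl group afterwards and runs the union as separate operations. It sets out from 5. DCC/DMAP coupling of 5 with 2,2-dimethyl-1,3-dioxane-4,6-dione (Meldrum's acid) in CH2Cl2 at 0 °C should give 5-(1-hydroxy-2,2-dimethyl-3-oxobutylidene)-2,2-dimethyl-1,3-dioxane-4,6-dione F1. Methanolysis in refluxing MeOH should give methyl 4,4-dimethyl-3,5-dioxohexanoate F2. NaOMe in MeOH at reflux should close the C6–C1 bond by Dieckmann condensation, now with no acetyl group to compete, and give filicinic acid F3. C-acetylation of one of its two equivalent ring CH positions (AcCl, AlCl3, PhNO2) should give 9, where the fallback comes back to the route; isolated 9 is then aminomethylated with [Me2N=CH2]I and joined to 3 as in the later stages of step 4.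

Step 3. What may go wrong: decarboxylation of 5 during activation, self-condensation of 7 through its enolisable methyl ketone, and slow C-acylation by the hindered acyl chloride. The fallback masks the ketone so that no β-keto acid or β-keto acyl chloride is handled. It sets out from 4. Ketalisation (ethylene glycol, TsOH, PhMe, water separator, reflux) should give ethyl 2-methyl-2-(2-methyl-1,3-dioxolan-2-yl)propanoate F4. Saponification (KOH, EtOH/H2O, reflux; no retro-Claisen path remains) should give 2-methyl-2-(2-methyl-1,3-dioxolan-2-yl)propanoic acid F5. (COCl)2 with pyridine in CH2Cl2 at 0 °C should give 2-methyl-2-(2-methyl-1,3-dioxolan-2-yl)propanoyl chloride F6, which acylates 6 under MgCl2/pyridine to methyl 2-acetyl-4-methyl-4-(2-methyl-1,3-dioxolan-2-yl)-3-oxopentanoate F7. Mild aqueous acid (1 M HCl, THF, rt) removes the ketal and the fallback comes back to the route at 8.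

Step 2. What may go wrong: retro-Claisen fragmentation of the non-enolisable β-keto ester by hydroxide in competition with the slow hydrolysis of the hindered ester. The fallback passes through a lower oxidation level, so that no ketone is present during the saponification. It sets out from 4. NaBH4 in EtOH at 0 °C should give racemic ethyl 3-hydroxy-2,2-dimethylbutanoate F8. LiOH in THF/H2O should give racemic 3-hydroxy-2,2-dimethylbutanoic acid F9, a stable acid. Oxidation with CrO3/H2SO4 in acetone at 0 °C and cold extraction restores the ketone (the stereocentre disappears), and the fallback comes back to the route at 5.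

Further compounds
F1 | step 4 | 5-(1-hydroxy-2,2-dimethyl-3-oxobutylidene)-2,2-dimethyl-1,3-dioxane-4,6-dione | CC(=O)C(C)(C)C(O)=C1C(=O)OC(C)(C)OC1=O
F2 | step 4 | methyl 4,4-dimethyl-3,5-dioxohexanoate | COC(=O)CC(=O)C(C)(C)C(C)=O
F3 | step 4 | filicinic acid (3,5-dihydroxy-4,4-dimethylcyclohexa-2,5-dien-1-one) | CC1(C)C(O)=CC(=O)C=C1O
F4 | step 3 | ethyl 2-methyl-2-(2-methyl-1,3-dioxolan-2-yl)propanoate | CCOC(=O)C(C)(C)C1(C)OCCO1
F5 | step 3 | 2-methyl-2-(2-methyl-1,3-dioxolan-2-yl)propanoic acid | CC1(OCCO1)C(C)(C)C(O)=O
F6 | step 3 | 2-methyl-2-(2-methyl-1,3-dioxolan-2-yl)propanoyl chloride | CC1(OCCO1)C(C)(C)C(Cl)=O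
F7 | step 3 | methyl 2-acetyl-4-methyl-4-(2-methyl-1,3-dioxolan-2-yl)-3-oxopentanoate | COC(=O)C(C(C)=O)C(=O)C(C)(C)C1(C)OCCO1
F8 | step 2 | ethyl 3-hydroxy-2,2-dimethylbutanoate (racemic) | CCOC(=O)C(C)(C)C(C)O
F9 | step 2 | 3-hydroxy-2,2-dimethylbutanoic acid (racemic) | CC(O)C(C)(C)C(O)=O
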